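**Plan**

1. Retrosynthetic cuts, in order: the two ArO–benzyl bonds; C3–O and C2–H together (syn hydration of a C2=C3 enol ether); the C2=C3 bond of the resulting 2,3-dihydrofuran (ring-closing metathesis); the enol ether CH2 (back to an ester C=O); the ester C–O bond; C4–C5 (allylboration).
2. Enabling feature: in the oxolane, C2 carries O1 and an aryl group, C3 carries a methyl and the hydroxyl, and C2–H and C3–OH lie on one face. That pair is a hydrated enol ether, so C2 can enter as the carbonyl carbon of an aroate on O1 and C3 as the inner carbon of an isopropenyl group on C4, which after methylenation are two 1,1-disubstituted alkenes placed for five-ring closure.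
3. Forward order: allylboration joins C5–C4–C3, esterification joins O1–C2, the ester is methylenated, metathesis closes the oxolane (the only ring formed) as a 2,3-dihydrofuran, then hydroboration–oxidation and debenzylation.
4. Stereochemistry: C5 (S) and C4 (R) come from the catalyst-controlled anti allylboration; C2 (R) and C3 (S) come together from syn hydroboration on the face opposite the C4 methyl.

Key step: step 5

Remark: in the prose the atoms are numbered as in the oxolane of the target (O1, C2 aryl-bearing next to the carbinol, C3 carbinol, C4, C5), also for open-chain precursors; compound names use their own locants. Compounds 1, 3 and 6 are taken as commercial.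

**Route**

Step 1
Reactants: 1 (E)-2-methylbut-2-en-1-ol
Product: 2 4,4,5,5-tetramethyl-2-[(E)-2-methylbut-2-en-1-yl]-1,3,2-dioxaborolane
Conditions: B2pin2 (1.2 equiv), Pd(MeCN)4(BF4)2 (5 mol %), DMSO/MeOH 1:1, 50 °C
Reagents that add atoms: bis(pinacolato)diboron, CC1(C)OB(OC1(C)C)B1OC(C)(C)C(C)(C)O1
Why: Palladium-catalysed borylation of an allylic alcohol should pass through an η3-allylpalladium species that takes up boron at its unsubstituted CH2 terminus, giving the linear allylboronate with the E geometry of the starting alcohol retained.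

Step 2
Reactants: 2 4,4,5,5-tetramethyl-2-[(E)-2-methylbut-2-en-1-yl]-1,3,2-dioxaborolane, 3 4-(benzyloxy)-3-methoxybenzaldehyde
Product: 5 (1S,2S)-1-[4-(benzyloxy)-3-methoxyphenyl]-2,3-dimethylbut-3-en-1-ol, via pinacol borate ester 4 (not isolated)
Conditions: (S)-3,3'-bis(2,4,6-triisopropylphenyl)-1,1'-binaphthyl-2,2'-diyl hydrogen phosphate (5 mol %), 4 Å sieves, toluene, −30 °C; aq. NaHCO3 work-up
Reagents that add atoms: none
Why: In this chiral phosphoric acid-catalysed allylboration the acid binds a boronate oxygen and the formyl group in a closed chair (Zimmerman–Traxler) transition state, the (S)-catalyst being chosen to direct attack to the Si face of the aryl aldehyde (carbinol carbon S, the future C5) while the E γ-methyl sits equatorial (anti methyl, the future C4), and work-up hydrolyses the borate.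

Step 3
Reactants: 5 (1S,2S)-1-[4-(benzyloxy)-3-methoxyphenyl]-2,3-dimethylbut-3-en-1-ol, 6 4-(benzyloxy)-3-methoxybenzoic acid
Product: 7 (1S,2S)-1-[4-(benzyloxy)-3-methoxyphenyl]-2,3-dimethylbut-3-en-1-yl 4-(benzyloxy)-3-methoxybenzoate
Conditions: DCC (1.2 equiv), DMAP (0.2 equiv), CH2Cl2, 0 °C → rt
Reagents that add atoms: none
Why: Steglich esterification acylates the hindered secondary alcohol at oxygen under neutral conditions, so the acid-sensitive electron-rich benzylic C–O bond and both stereocentres should be untouched.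

Step 4
Reactants: 7 (1S,2S)-1-[4-(benzyloxy)-3-methoxyphenyl]-2,3-dimethylbut-3-en-1-yl 4-(benzyloxy)-3-methoxybenzoate
Product: 8 1-(benzyloxy)-4-[1-({(1S,2S)-1-[4-(benzyloxy)-3-methoxyphenyl]-2,3-dimethylbut-3-en-1-yl}oxy)ethenyl]-2-methoxybenzene
Conditions: Cp2TiMe2 (3 equiv), toluene, 70 °C, dark; filtration through basic Al2O3
Reagents that add atoms: dimethyltitanocene, C[Ti](C)(C1C=CC=C1)C1C=CC=C1
Why: Carbonyl methylenation of an ester: thermolysis of Cp2TiMe2 gives Cp2Ti=CH2, which adds to the ester C=O and collapses through an oxatitanacyclobutane to the 1-arylvinyl ether under non-basic, weakly Lewis acidic conditions that should leave the benzylic ether, the isopropenyl group and both stereocentres intact.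

Step 5
Reactants: 8 1-(benzyloxy)-4-[1-({(1S,2S)-1-[4-(benzyloxy)-3-methoxyphenyl]-2,3-dimethylbut-3-en-1-yl}oxy)ethenyl]-2-methoxybenzene
Product: 9 (2S,3S)-2,5-bis[4-(benzyloxy)-3-methoxyphenyl]-3,4-dimethyl-2,3-dihydrofuran
Conditions: Mo(=CHCMe2Ph)(=N-2,6-iPr2C6H3)[OCMe(CF3)2]2 (20 mol %), benzene, 25 → 60 °C, argon sweep, base-washed glassware
Reagents that add atoms: none
Why: The molybdenum alkylidene exchanges its alkylidene ligand with one of the two 1,1-disubstituted alkenes of 8 by [2+2] cycloaddition and cycloreversion, and the tethered Mo=C then adds across the other alkene to a molybdacyclobutane whose cycloreversion gives the C2=C3 double bond and Mo=CH2, ethene being lost overall. The closest known reaction type is the molybdenum-catalysed ring-closing metathesis of olefinic enol ethers made by methylenation of esters, which gives cyclic enol ethers including fully substituted ones. The only ring closed is the five-membered oxygen ring, formed by metathesis with the new double bond endocyclic (C2 from the former ester carbon, C3 from the inner isopropenyl carbon), a closure favoured entropically and driven by loss of ethene. No stereocentre is created, and C4 and C5 should be carried through unchanged because the catalyst is neither basic nor protic and C4–H is not activated. The step needs cyclisation to win over intermolecular metathesis and over ionisation or [1,3]-shift of the benzylic vinyl ether: both alkenes are 1,1-disubstituted and do not homodimerise, the anti C4/C5 arrangement lets the two arms approach without a methyl/aryl eclipsing contact, and strictly neutral conditions protect the ether.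

Step 6
Reactants: 9 (2S,3S)-2,5-bis[4-(benzyloxy)-3-methoxyphenyl]-3,4-dimethyl-2,3-dihydrofuran
Product: 11 (2R,3S,4R,5S)-2,5-bis[4-(benzyloxy)-3-methoxyphenyl]-3,4-dimethyloxolan-3-ol, via alkylborane 10 (not isolated)
Conditions: BH3·THF (3 equiv), THF, 0 °C → rt; then aq. NaOH, H2O2, 0 °C → rt
Reagents that add atoms: borane–tetrahydrofuran (boron in 10), B.C1CCOC1; hydrogen peroxide (oxygen in 11), OO
Why: Hydroboration–oxidation of a cyclic enol ether puts boron on C3 (β to the ring oxygen and the aryl group) and hydrogen on C2 in a syn four-centre addition from the face opposite the C4 methyl, which flanks the carbon receiving boron (as in hydroboration of furanoid glycals), and C–B oxidation with retention then sets C2 (R) and C3 (S) together with C2–H, C3–OH and C4–H on one face.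

Step 7
Reactants: 11 (2R,3S,4R,5S)-2,5-bis[4-(benzyloxy)-3-methoxyphenyl]-3,4-dimethyloxolan-3-ol
Product: 12 (2R,3S,4R,5S)-2,5-bis(4-hydroxy-3-methoxyphenyl)-3,4-dimethyloxolan-3-ol
Conditions: H2 (1 atm), Pd/C (10 wt %), EtOAc, rt
Reagents that add atoms: none
Why: Hydrogenolysis of aryl benzyl ethers over palladium in a non-protic solvent at ambient pressure should be much faster than cleavage of the benzylic C–O bonds of the 2,5-diaryloxolane, so both phenols are freed without touching the ring, the tertiary alcohol or any stereocentre.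

**Compound list**

1 | (E)-2-methylbut-2-en-1-ol | C/C=C(\C)CO | starting material
2 | 4,4,5,5-tetramethyl-2-[(E)-2-methylbut-2-en-1-yl]-1,3,2-dioxaborolane | C/C=C(\C)CB1OC(C)(C)C(C)(C)O1 | intermediate
3 | 4-(benzyloxy)-3-methoxybenzaldehyde | COc1cc(C=O)ccc1OCc1ccccc1 | starting material
4 | 2-{[(1S,2S)-1-[4-(benzyloxy)-3-methoxyphenyl]-2,3-dimethylbut-3-en-1-yl]oxy}-4,4,5,5-tetramethyl-1,3,2-dioxaborolane | CC1(C)OB(O[C@H](c2ccc(OCc3ccccc3)c(OC)c2)[C@@H](C)C(C)=C)OC1(C)C | intermediate
5 | (1S,2S)-1-[4-(benzyloxy)-3-methoxyphenyl]-2,3-dimethylbut-3-en-1-ol | O[C@H](c1ccc(OCc2ccccc2)c(OC)c1)[C@@H](C)C(C)=C | intermediate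
6 | 4-(benzyloxy)-3-methoxybenzoic acid | COc1cc(C(=O)O)ccc1OCc1ccccc1 | starting material
7 | (1S,2S)-1-[4-(benzyloxy)-3-methoxyphenyl]-2,3-dimethylbut-3-en-1-yl 4-(benzyloxy)-3-methoxybenzoate | O=C(O[C@H](c1ccc(OCc2ccccc2)c(OC)c1)[C@@H](C)C(C)=C)c1ccc(OCc2ccccc2)c(OC)c1 | intermediate
8 | 1-(benzyloxy)-4-[1-({(1S,2S)-1-[4-(benzyloxy)-3-methoxyphenyl]-2,3-dimethylbut-3-en-1-yl}oxy)ethenyl]-2-methoxybenzene | C=C(O[C@H](c1ccc(OCc2ccccc2)c(OC)c1)[C@@H](C)C(C)=C)c1ccc(OCc2ccccc2)c(OC)c1 | intermediate
9 | (2S,3S)-2,5-bis[4-(benzyloxy)-3-methoxyphenyl]-3,4-dimethyl-2,3-dihydrofuran | COc1cc([C@H]2OC(c3ccc(OCc4ccccc4)c(OC)c3)=C(C)[C@@H]2C)ccc1OCc1ccccc1 | intermediate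
10 | [(2S,3R,4S,5S)-2,5-bis[4-(benzyloxy)-3-methoxyphenyl]-3,4-dimethyloxolan-3-yl]borane (BH2 on C3, cis to H on C2, trans to the C4 methyl) | COc1cc([C@H]2O[C@H](c3ccc(OCc4ccccc4)c(OC)c3)[C@@](C)(B)[C@@H]2C)ccc1OCc1ccccc1 | intermediate
11 | (2R,3S,4R,5S)-2,5-bis[4-(benzyloxy)-3-methoxyphenyl]-3,4-dimethyloxolan-3-ol | COc1cc([C@H]2O[C@H](c3ccc(OCc4ccccc4)c(OC)c3)[C@@](C)(O)[C@@H]2C)ccc1OCc1ccccc1 | intermediate
12 | (2R,3S,4R,5S)-2,5-bis(4-hydroxy-3-methoxyphenyl)-3,4-dimethyloxolan-3-ol | COc1cc([C@H]2O[C@H](c3ccc(O)c(OC)c3)[C@@](C)(O)[C@@H]2C)ccc1O | target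

**Step count and risks**

Total step count: 7. Longest linear sequence: 7 steps (1 → 2 → 5 → 7 → 8 → 9 → 11 → 12).

Steps most likely to fail:

Step 5. The ring closure may stall because two hindered 1,1-disubstituted alkenes must form a tetrasubstituted double bond. The catalyst may decompose before turnover, or the benzylic vinyl ether may ionise (this last risk also applies to step 4). The fallback sets out from 7 and bypasses 8. Lemieux–Johnson cleavage of the isopropenyl group (OsO4 cat., NaIO4, 2,6-lutidine, dioxane/H2O) should give the keto ester (1S,2R)-1-[4-(benzyloxy)-3-methoxyphenyl]-2-methyl-3-oxobutyl 4-(benzyloxy)-3-methoxybenzoate F1. An intramolecular McMurry-type keto ester coupling with low-valent titanium (TiCl3, Zn dust, DME, reflux) should then join the ketone carbon to the ester carbon as the same C2=C3 enol ether bond, returning to the route at 9.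

Step 6. Facial discrimination between the C4-methyl face and the C5-aryl face may be insufficient, or the C3 borane may undergo β-alkoxy elimination with ring opening. The fallback sets out from 9. Epoxidation with dimethyldioxirane (acetone/CH2Cl2, −78 °C) should give (1S,3S,4R,5S)-1,3-bis[4-(benzyloxy)-3-methoxyphenyl]-4,5-dimethyl-2,6-dioxabicyclo[3.1.0]hexane F2, the oxirane oxygen anti to the C4 methyl. Treated in the same flask with iBu2AlH (CH2Cl2, −78 °C), the aluminium-bound epoxide should open at C2 to the aryl-stabilised oxocarbenium ion and receive hydride from the aluminium alkoxide on the same face. The C2–H bond is thus formed cis to C3–O by intramolecular delivery, and no β-alkoxy borane is involved; the fallback returns to the route at 11.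

Step 2. Enantio- or diastereoselectivity may erode with the 2-methyl-substituted allylboronate, or Z isomer from geometry scrambling in step 1 may lead to the syn adduct. The fallback sets out from 3 and uses auxiliary control.
- MgCl2-catalysed anti-aldol of 3 with commercial (S)-4-benzyl-3-propionyl-1,3-oxazolidin-2-one (MgCl2 cat., Et3N, Me3SiCl, EtOAc, rt) should give (4S)-4-benzyl-3-[(2R,3S)-3-[4-(benzyloxy)-3-methoxyphenyl]-2-methyl-3-[(trimethylsilyl)oxy]propanoyl]-1,3-oxazolidin-2-one F3. The chelated Z-enolate is attacked on the face opposite the benzyl group through a boat transition state.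
- MeOH/CF3CO2H should free the aldol (4S)-4-benzyl-3-[(2R,3S)-3-[4-(benzyloxy)-3-methoxyphenyl]-3-hydroxy-2-methylpropanoyl]-1,3-oxazolidin-2-one F4.
- Transamination (AlMe3, MeNH(OMe)·HCl, CH2Cl2) should give (2R,3S)-3-[4-(benzyloxy)-3-methoxyphenyl]-3-hydroxy-N-methoxy-N,2-dimethylpropanamide F5.
- Et3SiCl/imidazole should give its silyl ether (2R,3S)-3-[4-(benzyloxy)-3-methoxyphenyl]-N-methoxy-N,2-dimethyl-3-[(triethylsilyl)oxy]propanamide F6.
- MeMgBr (THF, 0 °C) should give (3R,4S)-4-[4-(benzyloxy)-3-methoxyphenyl]-3-methyl-4-[(triethylsilyl)oxy]butan-2-one F7.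
- Cp2TiMe2 (toluene, 70 °C) should give {[(1S,2S)-1-[4-(benzyloxy)-3-methoxyphenyl]-2,3-dimethylbut-3-en-1-yl]oxy}triethylsilane F8.
- Bu4NF (THF, 0 °C) returns to the route at 5.

Further compounds
F1 | step 5 | (1S,2R)-1-[4-(benzyloxy)-3-methoxyphenyl]-2-methyl-3-oxobutyl 4-(benzyloxy)-3-methoxybenzoate | O=C(O[C@H](c1ccc(OCc2ccccc2)c(OC)c1)[C@@H](C)C(C)=O)c1ccc(OCc2ccccc2)c(OC)c1
F2 | step 6 | (1S,3S,4R,5S)-1,3-bis[4-(benzyloxy)-3-methoxyphenyl]-4,5-dimethyl-2,6-dioxabicyclo[3.1.0]hexane | COc1cc([C@H]2O[C@@]3(c4ccc(OCc5ccccc5)c(OC)c4)O[C@@]3(C)[C@@H]2C)ccc1OCc1ccccc1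
F3 | step 2 | (4S)-4-benzyl-3-[(2R,3S)-3-[4-(benzyloxy)-3-methoxyphenyl]-2-methyl-3-[(trimethylsilyl)oxy]propanoyl]-1,3-oxazolidin-2-one | O=C1OC[C@H](Cc2ccccc2)N1C(=O)[C@H](C)[C@H](O[Si](C)(C)C)c1ccc(OCc2ccccc2)c(OC)c1
F4 | step 2 | (4S)-4-benzyl-3-[(2R,3S)-3-[4-(benzyloxy)-3-methoxyphenyl]-3-hydroxy-2-methylpropanoyl]-1,3-oxazolidin-2-one | O=C1OC[C@H](Cc2ccccc2)N1C(=O)[C@H](C)[C@H](O)c1ccc(OCc2ccccc2)c(OC)c1
F5 | step 2 | (2R,3S)-3-[4-(benzyloxy)-3-methoxyphenyl]-3-hydroxy-N-methoxy-N,2-dimethylpropanamide | CON(C)C(=O)[C@H](C)[C@H](O)c1ccc(OCc2ccccc2)c(OC)c1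
F6 | step 2 | (2R,3S)-3-[4-(benzyloxy)-3-methoxyphenyl]-N-methoxy-N,2-dimethyl-3-[(triethylsilyl)oxy]propanamide | CON(C)C(=O)[C@H](C)[C@H](O[Si](CC)(CC)CC)c1ccc(OCc2ccccc2)c(OC)c1
F7 | step 2 | (3R,4S)-4-[4-(benzyloxy)-3-methoxyphenyl]-3-methyl-4-[(triethylsilyl)oxy]butan-2-one | CC(=O)[C@H](C)[C@H](O[Si](CC)(CC)CC)c1ccc(OCc2ccccc2)c(OC)c1
F8 | step 2 | {[(1S,2S)-1-[4-(benzyloxy)-3-methoxyphenyl]-2,3-dimethylbut-3-en-1-yl]oxy}triethylsilane | CC[Si](CC)(CC)O[C@H](c1ccc(OCc2ccccc2)c(OC)c1)[C@@H](C)C(C)=C
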